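**Retrosynthetic overview**
1. Target ⇒ C8 alcohol of the macrocyclic lactone + (2S,3R)-2,3-dimethyloxirane-2-carboxylic acid (Yamaguchi ester last; acid from (E)-2-methylbut-2-en-1-ol by Sharpless epoxidation and oxidation).
2. Ten-membered carbocycle + α-methylene-γ-lactone ⇒ acyclic C6 epoxy aldehyde / C13 allylic bromide: intramolecular CrCl2 allylation (C6–C7), then lactonisation.
3. Acyclic chain ⇒ C9–C10 bond by chelation-controlled addition of a (Z)-α-magnesio enynoate (West fragment) to an α-PMB-oxy aldehyde (East fragment); C2=C3 cis by Lindlar reduction.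
4. West fragment ⇐ (E)-3-methylpent-2-en-4-yn-1-ol (Sharpless epoxidation sets C4/C5; formylation; iodo-Wittig). East fragment ⇐ diethyl D-tartrate (C8) by PMB-acetal opening, glycol cleavage and Wittig.
5. Ring order: C4–C5 oxirane (step 1); side-chain oxirane in a separate branch (step 18); carbocycle and γ-lactone together (step 16).

Assumption: C-locants in the text are the germacrane locants of the target (C6 lactone carbinol; C12 lactone carbonyl; C13 exocyclic methylene; C14 ester carbon on C10; C15 methyl on C4).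

Step 1
Reactants: 1 (2E)-3-methylpent-2-en-4-yn-1-ol
Product: 2 [(2R,3R)-3-ethynyl-3-methyloxiran-2-yl]methanol
Conditions: Ti(OiPr)4 (10 mol %), D-(−)-diisopropyl tartrate (12 mol %), t-BuOOH, 4 Å molecular sieves (Na12Al12Si12O48), CH2Cl2, −20 °C
Reagents that add atoms: tert-butyl hydroperoxide, CC(C)(C)OO
Why: Katsuki–Sharpless asymmetric epoxidation touches only the allylic-alcohol alkene, and the D-(−)-tartrate ligand delivers oxygen to the face that gives the 2R,3R oxirane (C4 R, C5 R), the mirror image of the 2S,3S outcome of L-(+)-tartrate with geraniol-type alcohols.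

Step 2
Reactants: 2 [(2R,3R)-3-ethynyl-3-methyloxiran-2-yl]methanol
Product: 3 tert-butyl{[(2R,3R)-3-ethynyl-3-methyloxiran-2-yl]methoxy}dimethylsilane
Conditions: TBSCl, imidazole, CH2Cl2, 0 °C → rt
Reagents that add atoms: tert-butyldimethylsilyl chloride, CC(C)(C)[Si](C)(C)Cl
Why: Silylation of the primary alcohol masks C6–OH for the organometallic steps without touching a stereocentre.

Step 3
Reactants: 3 tert-butyl{[(2R,3R)-3-ethynyl-3-methyloxiran-2-yl]methoxy}dimethylsilane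
Product: 4 3-[(2R,3R)-3-{[(tert-butyldimethylsilyl)oxy]methyl}-2-methyloxiran-2-yl]prop-2-ynal
Conditions: n-BuLi, THF, −78 °C; DMF, −78 → 0 °C; inverse quench into aq. KH2PO4
Reagents that add atoms: N,N-dimethylformamide, CN(C)C=O
Why: Formylation of the lithium acetylide with DMF gives the ynal (C1), and the oxirane is inert to the acetylide at −78 °C.

Step 4
Reactants: 4 3-[(2R,3R)-3-{[(tert-butyldimethylsilyl)oxy]methyl}-2-methyloxiran-2-yl]prop-2-ynal; 5 methyl 2-(triphenyl-λ5-phosphanylidene)acetate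
Product: 7 methyl (2Z)-5-[(2R,3R)-3-{[(tert-butyldimethylsilyl)oxy]methyl}-2-methyloxiran-2-yl]-2-iodopent-2-en-4-ynoate, via iodo ylide 6 (not isolated)
Conditions: 5, N-iodosuccinimide, CH2Cl2, −20 °C, 30 min; then 4, −20 °C → rt
Reagents that add atoms: N-iodosuccinimide, O=C1CCC(=O)N1I
Why: Wittig olefination with the α-iodo stabilised ylide places the ester trans to the alkynyl residue, so iodine (the later C9 position) sits cis to C2 in the 2Z iodide.

Step 5
Reactants: 8 diethyl (2S,3S)-2,3-dihydroxybutanedioate (diethyl D-tartrate)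
Product: 9 diethyl (4S,5S)-2-(4-methoxyphenyl)-1,3-dioxolane-4,5-dicarboxylate
Conditions: 4-methoxybenzaldehyde dimethyl acetal, camphorsulfonic acid (cat.), toluene, 60 °C, reduced pressure
Reagents that add atoms: 4-methoxybenzaldehyde dimethyl acetal, COc1ccc(C(OC)OC)cc1
Why: Acid-catalysed transacetalisation of the C2-symmetric diol gives a single acetal and leaves both stereocentres untouched.

Step 6
Reactants: 9 diethyl (4S,5S)-2-(4-methoxyphenyl)-1,3-dioxolane-4,5-dicarboxylate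
Product: 10 (2R,3R)-3-[(4-methoxyphenyl)methoxy]butane-1,2,4-triol
Conditions: i-Bu2AlH (6 equiv), CH2Cl2, −78 °C → rt; aq. KNaC4H4O6
Reagents that add atoms: none
Why: Hydride reduction of both esters and reductive opening of the 4-methoxybenzylidene acetal give the mono-PMB triol, and C2 symmetry makes the two possible ring-opening products identical.

Step 7
Reactants: 10 (2R,3R)-3-[(4-methoxyphenyl)methoxy]butane-1,2,4-triol
Product: 11 (2R)-3-hydroxy-2-[(4-methoxyphenyl)methoxy]propanal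
Conditions: NaIO4, NaHCO3, CH2Cl2/H2O, 0 °C → rt
Reagents that add atoms: none
Why: Malaprade glycol cleavage removes the terminal diol carbon and keeps the PMB-bearing stereocentre (future C8).

Step 8
Reactants: 5 methyl 2-(triphenyl-λ5-phosphanylidene)acetate
Product: 13 methyl 2-(triphenyl-λ5-phosphanylidene)-3-{[tri(propan-2-yl)silyl]oxy}propanoate, via phosphonium chloride 12 (not isolated)
Conditions: 5 (2 equiv), (triisopropylsiloxy)methyl chloride, CH2Cl2, 0 °C → rt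
Reagents that add atoms: [(triisopropylsilyl)oxy]methyl chloride, CC(C)[Si](OCCl)(C(C)C)C(C)C
Why: C-Alkylation of the stabilised ylide by the reactive α-chloro ether, then transylidation by the second equivalent of 5, gives the α-substituted ylide that carries C11, C12 and C13.

Step 9
Reactants: 11 (2R)-3-hydroxy-2-[(4-methoxyphenyl)methoxy]propanal; 13 methyl 2-(triphenyl-λ5-phosphanylidene)-3-{[tri(propan-2-yl)silyl]oxy}propanoate
Product: 14 methyl (2E,4S)-5-hydroxy-4-[(4-methoxyphenyl)methoxy]-2-({[tri(propan-2-yl)silyl]oxy}methyl)pent-2-enoate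
Conditions: toluene, 60 °C
Reagents that add atoms: none
Why: Wittig olefination with an α-substituted stabilised ylide under neutral conditions gives the E enoate (ester trans to C8) without epimerising the α-alkoxy aldehyde.

Step 10
Reactants: 14 methyl (2E,4S)-5-hydroxy-4-[(4-methoxyphenyl)methoxy]-2-({[tri(propan-2-yl)silyl]oxy}methyl)pent-2-enoate
Product: 15 methyl (2E,4S)-4-[(4-methoxyphenyl)methoxy]-5-oxo-2-({[tri(propan-2-yl)silyl]oxy}methyl)pent-2-enoate
Conditions: Dess–Martin periodinane, NaHCO3, CH2Cl2, 0 °C; used at once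
Reagents that add atoms: none
Why: Buffered Dess–Martin oxidation gives the C9 aldehyde under non-basic conditions that preserve the C8 stereocentre.

Step 11
Reactants: 7 methyl (2Z)-5-[(2R,3R)-3-{[(tert-butyldimethylsilyl)oxy]methyl}-2-methyloxiran-2-yl]-2-iodopent-2-en-4-ynoate; 15 methyl (2E,4S)-4-[(4-methoxyphenyl)methoxy]-5-oxo-2-({[tri(propan-2-yl)silyl]oxy}methyl)pent-2-enoate
Product: 18 dimethyl (2E,4S,5S,6E)-5-(acetyloxy)-6-{3-[(2R,3R)-3-{[(tert-butyldimethylsilyl)oxy]methyl}-2-methyloxiran-2-yl]prop-2-yn-1-ylidene}-4-[(4-methoxyphenyl)methoxy]-2-({[tri(propan-2-yl)silyl]oxy}methyl)hept-2-enedioate, via alkenylmagnesium chloride 16 (not isolated), via chloromagnesium alkoxide 17 (not isolated)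
Conditions: 7, i-PrMgCl·LiCl, THF, −78 °C, 20 min; then 15 premixed with MgBr2·OEt2, CH2Cl2, −78 °C; then Ac2O, −78 → 0 °C
Reagents that add atoms: acetic anhydride, CC(=O)OC(C)=O
Why: Iodine–magnesium exchange gives an α-magnesio enoate that keeps its geometry at −78 °C and adds to the aldehyde under Cram-chelate control (magnesium bridging the carbonyl and PMB-ether oxygens), which sets C9 as S (8,9-syn) before the alkoxide is acetylated in the flask.

Step 12
Reactants: 18 the 2,3-alkyne diester of step 11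
Product: 19 dimethyl (2E,4S,5S,6E)-5-(acetyloxy)-6-{(2Z)-3-[(2R,3R)-3-{[(tert-butyldimethylsilyl)oxy]methyl}-2-methyloxiran-2-yl]prop-2-en-1-ylidene}-4-[(4-methoxyphenyl)methoxy]-2-({[tri(propan-2-yl)silyl]oxy}methyl)hept-2-enedioate
Conditions: H2 (1 atm), Pd/CaCO3 poisoned with Pb(OAc)2, quinoline, EtOAc, rt
Reagents that add atoms: none
Why: Lindlar semihydrogenation adds H2 syn to the alkyne to give the 2Z alkene while the poisoned catalyst spares the electron-poor trisubstituted alkenes, the oxirane and the acetate.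

Step 13
Reactants: 19 the bis-silyl E,Z-diene diester of step 12
Product: 20 dimethyl (2E,4S,5S,6E)-5-(acetyloxy)-2-(hydroxymethyl)-6-{(2Z)-3-[(2R,3R)-3-(hydroxymethyl)-2-methyloxiran-2-yl]prop-2-en-1-ylidene}-4-[(4-methoxyphenyl)methoxy]hept-2-enedioate
Conditions: HF·pyridine, pyridine, THF, 0 °C → rt
Reagents that add atoms: none
Why: Buffered fluoride desilylation removes both primary silyl ethers and leaves the oxirane, acetate and PMB ether intact.

Step 14
Reactants: 20 the diol of step 13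
Product: 21 dimethyl (2Z,4S,5S,6E)-5-(acetyloxy)-2-(bromomethyl)-6-{(2Z)-3-[(2R,3R)-3-(hydroxymethyl)-2-methyloxiran-2-yl]prop-2-en-1-ylidene}-4-[(4-methoxyphenyl)methoxy]hept-2-enedioate
Conditions: N-bromosuccinimide, Me2S, CH2Cl2, −20 °C; then 20 (1.0 equiv reagent), −20 → 0 °C
Reagents that add atoms: N-bromosuccinimide, O=C1CCC(=O)N1Br
Why: Corey–Kim halogenation converts the allylic primary alcohol (C13) into the bromide, whereas the non-allylic epoxy carbinol (C6) is not displaced under these conditions.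

Step 15
Reactants: 21 the allylic bromide of step 14
Product: 22 dimethyl (2Z,4S,5S,6E)-5-(acetyloxy)-2-(bromomethyl)-6-{(2Z)-3-[(2R,3S)-3-formyl-2-methyloxiran-2-yl]prop-2-en-1-ylidene}-4-[(4-methoxyphenyl)methoxy]hept-2-enedioate
Conditions: Dess–Martin periodinane, NaHCO3, CH2Cl2, 0 °C
Reagents that add atoms: none
Why: Neutral Dess–Martin oxidation gives the C6 epoxy aldehyde and tolerates the allylic bromide (C5 is unchanged in space and becomes S only through the priority change).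

Step 16
Reactants: 22 the bromo epoxy aldehyde of step 15
Product: 24 methyl (1(10)E,2Z,4R,5R,6S,7R,8S,9S)-9-acetoxy-4,5-epoxy-8-[(4-methoxybenzyl)oxy]germacra-1(10),2,11(13)-trien-12,6-olid-14-oate, via hydroxy diester 23 (not isolated)
Conditions: CrCl2 (10 equiv), THF/DMF (10:1), 0.003 M, syringe-pump addition of 22, rt; then 40 °C
Reagents that add atoms: none
Why: Intramolecular Nozaki–Hiyama (Barbier-type) 2-(alkoxycarbonyl)allylation closes the ten-membered ring through C7 via a chair transition state that places C6–O and C7–C8 anti (trans-lactone), the C5 oxirane steers the aldehyde face to give 6S,7R by analogy with chromium-mediated closures of 4,5-epoxygermacranolides, and the alkoxide then lactonises onto C12.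

Step 17
Reactants: 24 the PMB-protected macrocyclic lactone of step 16
Product: 25 methyl (1(10)E,2Z,4R,5R,6S,7R,8S,9S)-9-acetoxy-4,5-epoxy-8-hydroxygermacra-1(10),2,11(13)-trien-12,6-olid-14-oate
Conditions: DDQ, CH2Cl2/pH 7 phosphate buffer, 0 °C → rt
Reagents that add atoms: none
Why: Oxidative PMB cleavage by DDQ (benzylic oxidation to the oxocarbenium ion, then hydrolysis) frees C8–OH without touching the esters, oxirane or electron-poor alkenes.

Step 18
Reactants: 26 (2E)-2-methylbut-2-en-1-ol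
Product: 27 [(2R,3R)-2,3-dimethyloxiran-2-yl]methanol
Conditions: Ti(OiPr)4 (10 mol %), D-(−)-diisopropyl tartrate (12 mol %), t-BuOOH, 4 Å molecular sieves (Na12Al12Si12O48), CH2Cl2, −20 °C
Reagents that add atoms: tert-butyl hydroperoxide, CC(C)(C)OO
Why: Katsuki–Sharpless asymmetric epoxidation with the D-(−)-tartrate ligand gives the 2R,3R epoxy alcohol from the E allylic alcohol, with the two methyl groups cis as in the alkene.

Step 19
Reactants: 27 [(2R,3R)-2,3-dimethyloxiran-2-yl]methanol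
Product: 28 (2S,3R)-2,3-dimethyloxirane-2-carboxylic acid
Conditions: TEMPO (cat.), PhI(OAc)2, MeCN/H2O (1:1), rt
Reagents that add atoms: water, O
Why: TEMPO-catalysed oxidation takes the primary alcohol through the aldehyde hydrate to the acid without opening the oxirane (C2 becomes S only through the priority change).

Step 20
Reactants: 25 methyl (1(10)E,2Z,4R,5R,6S,7R,8S,9S)-9-acetoxy-4,5-epoxy-8-hydroxygermacra-1(10),2,11(13)-trien-12,6-olid-14-oate; 28 (2S,3R)-2,3-dimethyloxirane-2-carboxylic acid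
Product: 30 methyl (1(10)E,2Z,4R,5R,6S,7R,8S,9S)-9-acetoxy-8-{[(2S,3R)-2,3-dimethyloxirane-2-carbonyl]oxy}-4,5-epoxygermacra-1(10),2,11(13)-trien-12,6-olid-14-oate, via mixed anhydride 29 (not isolated)
Conditions: 28, 2,4,6-trichlorobenzoyl chloride, Et3N, THF, 0 °C; then 25, DMAP, toluene, rt
Reagents that add atoms: none
Why: Yamaguchi esterification acylates the hindered C8–OH through the mixed anhydride under DMAP catalysis, with retention at every stereocentre.

**Compound list**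
1 | (2E)-3-methylpent-2-en-4-yn-1-ol | C#C/C(C)=C/CO | starting material
2 | [(2R,3R)-3-ethynyl-3-methyloxiran-2-yl]methanol | C#C[C@@]1(C)O[C@@H]1CO | intermediate
3 | tert-butyl{[(2R,3R)-3-ethynyl-3-methyloxiran-2-yl]methoxy}dimethylsilane | C#C[C@@]1(C)O[C@@H]1CO[Si](C)(C)C(C)(C)C | intermediate
4 | 3-[(2R,3R)-3-{[(tert-butyldimethylsilyl)oxy]methyl}-2-methyloxiran-2-yl]prop-2-ynal | O=CC#C[C@@]1(C)O[C@@H]1CO[Si](C)(C)C(C)(C)C | intermediate
5 | methyl 2-(triphenyl-λ5-phosphanylidene)acetate | COC(=O)C=P(c1ccccc1)(c1ccccc1)c1ccccc1 | starting material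
6 | methyl 2-iodo-2-(triphenyl-λ5-phosphanylidene)acetate | COC(=O)C(I)=P(c1ccccc1)(c1ccccc1)c1ccccc1 | intermediate
7 | methyl (2Z)-5-[(2R,3R)-3-{[(tert-butyldimethylsilyl)oxy]methyl}-2-methyloxiran-2-yl]-2-iodopent-2-en-4-ynoate | COC(=O)/C(I)=C/C#C[C@@]1(C)O[C@@H]1CO[Si](C)(C)C(C)(C)C | intermediate
8 | diethyl (2S,3S)-2,3-dihydroxybutanedioate (diethyl D-tartrate) | CCOC(=O)[C@@H](O)[C@H](O)C(=O)OCC | starting material
9 | diethyl (4S,5S)-2-(4-methoxyphenyl)-1,3-dioxolane-4,5-dicarboxylate | CCOC(=O)[C@H]1OC(c2ccc(OC)cc2)O[C@@H]1C(=O)OCC | intermediate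
10 | (2R,3R)-3-[(4-methoxyphenyl)methoxy]butane-1,2,4-triol | OC[C@@H](O)[C@H](OCc1ccc(OC)cc1)CO | intermediate
11 | (2R)-3-hydroxy-2-[(4-methoxyphenyl)methoxy]propanal | O=C[C@H](OCc1ccc(OC)cc1)CO | intermediate
12 | [1-methoxy-1-oxo-3-{[tri(propan-2-yl)silyl]oxy}propan-2-yl]triphenylphosphonium chloride | COC(=O)C(CO[Si](C(C)C)(C(C)C)C(C)C)[P+](c1ccccc1)(c1ccccc1)c1ccccc1.[Cl-] | intermediate
13 | methyl 2-(triphenyl-λ5-phosphanylidene)-3-{[tri(propan-2-yl)silyl]oxy}propanoate | COC(=O)C(CO[Si](C(C)C)(C(C)C)C(C)C)=P(c1ccccc1)(c1ccccc1)c1ccccc1 | intermediate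
14 | methyl (2E,4S)-5-hydroxy-4-[(4-methoxyphenyl)methoxy]-2-({[tri(propan-2-yl)silyl]oxy}methyl)pent-2-enoate | COC(=O)/C(CO[Si](C(C)C)(C(C)C)C(C)C)=C/[C@H](OCc1ccc(OC)cc1)CO | intermediate
15 | methyl (2E,4S)-4-[(4-methoxyphenyl)methoxy]-5-oxo-2-({[tri(propan-2-yl)silyl]oxy}methyl)pent-2-enoate | COC(=O)/C(CO[Si](C(C)C)(C(C)C)C(C)C)=C/[C@H](OCc1ccc(OC)cc1)C=O | intermediate
16 | methyl (2Z)-5-[(2R,3R)-3-{[(tert-butyldimethylsilyl)oxy]methyl}-2-methyloxiran-2-yl]-2-(chloromagnesio)pent-2-en-4-ynoate | COC(=O)/C([Mg]Cl)=C/C#C[C@@]1(C)O[C@@H]1CO[Si](C)(C)C(C)(C)C | intermediate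
17 | dimethyl (2E,4S,5S,6E)-6-{3-[(2R,3R)-3-{[(tert-butyldimethylsilyl)oxy]methyl}-2-methyloxiran-2-yl]prop-2-yn-1-ylidene}-5-[(chloromagnesio)oxy]-4-[(4-methoxyphenyl)methoxy]-2-({[tri(propan-2-yl)silyl]oxy}methyl)hept-2-enedioate | CC(C)[Si](OC/C(C(=O)OC)=C\[C@H](OCc1ccc(OC)cc1)[C@@H](O[Mg]Cl)/C(C(=O)OC)=C\C#C[C@@]1(C)O[C@@H]1CO[Si](C)(C)C(C)(C)C)(C(C)C)C(C)C | intermediate
18 | dimethyl (2E,4S,5S,6E)-5-(acetyloxy)-6-{3-[(2R,3R)-3-{[(tert-butyldimethylsilyl)oxy]methyl}-2-methyloxiran-2-yl]prop-2-yn-1-ylidene}-4-[(4-methoxyphenyl)methoxy]-2-({[tri(propan-2-yl)silyl]oxy}methyl)hept-2-enedioate | CC(C)[Si](OC/C(C(=O)OC)=C\[C@H](OCc1ccc(OC)cc1)[C@@H](OC(C)=O)/C(C(=O)OC)=C\C#C[C@@]1(C)O[C@@H]1CO[Si](C)(C)C(C)(C)C)(C(C)C)C(C)C | intermediate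
19 | dimethyl (2E,4S,5S,6E)-5-(acetyloxy)-6-{(2Z)-3-[(2R,3R)-3-{[(tert-butyldimethylsilyl)oxy]methyl}-2-methyloxiran-2-yl]prop-2-en-1-ylidene}-4-[(4-methoxyphenyl)methoxy]-2-({[tri(propan-2-yl)silyl]oxy}methyl)hept-2-enedioate | CC(C)[Si](OC/C(C(=O)OC)=C\[C@H](OCc1ccc(OC)cc1)[C@@H](OC(C)=O)/C(C(=O)OC)=C\C=C/[C@@]1(C)O[C@@H]1CO[Si](C)(C)C(C)(C)C)(C(C)C)C(C)C | intermediate
20 | dimethyl (2E,4S,5S,6E)-5-(acetyloxy)-2-(hydroxymethyl)-6-{(2Z)-3-[(2R,3R)-3-(hydroxymethyl)-2-methyloxiran-2-yl]prop-2-en-1-ylidene}-4-[(4-methoxyphenyl)methoxy]hept-2-enedioate | OC/C(C(=O)OC)=C\[C@H](OCc1ccc(OC)cc1)[C@@H](OC(C)=O)/C(C(=O)OC)=C\C=C/[C@@]1(C)O[C@@H]1CO | intermediate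
21 | dimethyl (2Z,4S,5S,6E)-5-(acetyloxy)-2-(bromomethyl)-6-{(2Z)-3-[(2R,3R)-3-(hydroxymethyl)-2-methyloxiran-2-yl]prop-2-en-1-ylidene}-4-[(4-methoxyphenyl)methoxy]hept-2-enedioate | BrC/C(C(=O)OC)=C\[C@H](OCc1ccc(OC)cc1)[C@@H](OC(C)=O)/C(C(=O)OC)=C\C=C/[C@@]1(C)O[C@@H]1CO | intermediate
22 | dimethyl (2Z,4S,5S,6E)-5-(acetyloxy)-2-(bromomethyl)-6-{(2Z)-3-[(2R,3S)-3-formyl-2-methyloxiran-2-yl]prop-2-en-1-ylidene}-4-[(4-methoxyphenyl)methoxy]hept-2-enedioate | BrC/C(C(=O)OC)=C\[C@H](OCc1ccc(OC)cc1)[C@@H](OC(C)=O)/C(C(=O)OC)=C\C=C/[C@@]1(C)O[C@@H]1C=O | intermediate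
23 | dimethyl (1(10)E,2Z,4R,5R,6S,7S,8S,9S)-9-acetoxy-4,5-epoxy-6-hydroxy-8-[(4-methoxybenzyl)oxy]germacra-1(10),2,11(13)-triene-12,14-dioate | C=C(C(=O)OC)[C@@H]1[C@H](OCc2ccc(OC)cc2)[C@@H](OC(C)=O)/C(C(=O)OC)=C\C=C/[C@@]2(C)O[C@@H]2[C@H]1O | intermediate
24 | methyl (1(10)E,2Z,4R,5R,6S,7R,8S,9S)-9-acetoxy-4,5-epoxy-8-[(4-methoxybenzyl)oxy]germacra-1(10),2,11(13)-trien-12,6-olid-14-oate | C=C1C(=O)O[C@H]2[C@H]1[C@H](OCc1ccc(OC)cc1)[C@@H](OC(C)=O)/C(C(=O)OC)=C\C=C/[C@@]1(C)O[C@H]21 | intermediate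
25 | methyl (1(10)E,2Z,4R,5R,6S,7R,8S,9S)-9-acetoxy-4,5-epoxy-8-hydroxygermacra-1(10),2,11(13)-trien-12,6-olid-14-oate | C=C1C(=O)O[C@H]2[C@H]1[C@H](O)[C@@H](OC(C)=O)/C(C(=O)OC)=C\C=C/[C@@]1(C)O[C@H]21 | intermediate
26 | (2E)-2-methylbut-2-en-1-ol | C/C=C(\C)CO | starting material
27 | [(2R,3R)-2,3-dimethyloxiran-2-yl]methanol | OC[C@@]1(C)O[C@@H]1C | intermediate
28 | (2S,3R)-2,3-dimethyloxirane-2-carboxylic acid | O=C(O)[C@@]1(C)O[C@@H]1C | intermediate
29 | (2S,3R)-2,3-dimethyloxirane-2-carboxylic 2,4,6-trichlorobenzoic anhydride | O=C(OC(=O)c1c(Cl)cc(Cl)cc1Cl)[C@@]1(C)O[C@@H]1C | intermediate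
30 | methyl (1(10)E,2Z,4R,5R,6S,7R,8S,9S)-9-acetoxy-8-{[(2S,3R)-2,3-dimethyloxirane-2-carbonyl]oxy}-4,5-epoxygermacra-1(10),2,11(13)-trien-12,6-olid-14-oate (CNP0229507.7) | C=C1C(=O)O[C@H]2[C@H]1[C@H](OC(=O)[C@@]1(C)O[C@@H]1C)[C@@H](OC(C)=O)/C(C(=O)OC)=C\C=C/[C@@]1(C)O[C@H]21 | target

**Totals**
Total step count: 20.
Longest linear sequence: 13 steps (8 → 9 → 10 → 11 → 14 → 15 → 18 → 19 → 20 → 21 → 22 → 24 → 25 → 30; steps 5, 6, 7, 9, 10, 11, 12, 13, 14, 15, 16, 17, 20).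

**Three steps most likely to fail**

Step 11 (C9–C10 coupling). The α-magnesio enoate may scramble the C10=C1 geometry through its allenoate form, or chelation may be incomplete and lower the 8,9-syn ratio. Fallback: set out from 7 (with 15) and couple by a Nozaki–Hiyama–Kishi reaction (CrCl2, cat. NiCl2, DMSO/THF, rt). The alkenylchromium keeps its geometry but adds under Felkin–Anh control, so the main product is the 9R alcohol dimethyl (2E,4S,5R,6E)-6-{3-[(2R,3R)-3-{[(tert-butyldimethylsilyl)oxy]methyl}-2-methyloxiran-2-yl]prop-2-yn-1-ylidene}-5-hydroxy-4-[(4-methoxyphenyl)methoxy]-2-({[tri(propan-2-yl)silyl]oxy}methyl)hept-2-enedioate F1. Mitsunobu reaction of F1 with acetic acid (PPh3, diisopropyl azodicarboxylate, toluene, 0 °C) installs the acetate with inversion at C9 and comes back to the route at 18.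

Step 12 (semihydrogenation). Over-reduction of the dienoate or loss of the allylic acetate or oxirane on the fully assembled chain is possible. Fallback: set the cis alkene on the small West fragment, setting out from 3. n-BuLi and paraformaldehyde give 3-[(2R,3R)-3-{[(tert-butyldimethylsilyl)oxy]methyl}-2-methyloxiran-2-yl]prop-2-yn-1-ol F2. Lindlar reduction of this simple alkyne gives (2Z)-3-[(2R,3R)-3-{[(tert-butyldimethylsilyl)oxy]methyl}-2-methyloxiran-2-yl]prop-2-en-1-ol F3. MnO2 oxidation gives (2Z)-3-[(2R,3R)-3-{[(tert-butyldimethylsilyl)oxy]methyl}-2-methyloxiran-2-yl]prop-2-enal F4. The iodo-Wittig reaction with 6 gives methyl (2Z,4Z)-5-[(2R,3R)-3-{[(tert-butyldimethylsilyl)oxy]methyl}-2-methyloxiran-2-yl]-2-iodopenta-2,4-dienoate F5. F5 is then taken through the magnesium exchange, addition to 15 and acetylation exactly as 7 was, and comes back to the route at 19.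

Step 16 (macrocyclisation). The chromium closure may give the wrong C6/C7 diastereomer next to the C8 stereocentre, oligomerise, or eliminate the C8 ether from the allylchromium.

**Further compounds**
F1 | step 11 | dimethyl (2E,4S,5R,6E)-6-{3-[(2R,3R)-3-{[(tert-butyldimethylsilyl)oxy]methyl}-2-methyloxiran-2-yl]prop-2-yn-1-ylidene}-5-hydroxy-4-[(4-methoxyphenyl)methoxy]-2-({[tri(propan-2-yl)silyl]oxy}methyl)hept-2-enedioate | CC(C)[Si](OC/C(C(=O)OC)=C\[C@H](OCc1ccc(OC)cc1)[C@H](O)/C(C(=O)OC)=C\C#C[C@@]1(C)O[C@@H]1CO[Si](C)(C)C(C)(C)C)(C(C)C)C(C)C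
F2 | step 12 | 3-[(2R,3R)-3-{[(tert-butyldimethylsilyl)oxy]methyl}-2-methyloxiran-2-yl]prop-2-yn-1-ol | OCC#C[C@@]1(C)O[C@@H]1CO[Si](C)(C)C(C)(C)C
F3 | step 12 | (2Z)-3-[(2R,3R)-3-{[(tert-butyldimethylsilyl)oxy]methyl}-2-methyloxiran-2-yl]prop-2-en-1-ol | OC/C=C\[C@@]1(C)O[C@@H]1CO[Si](C)(C)C(C)(C)C
F4 | step 12 | (2Z)-3-[(2R,3R)-3-{[(tert-butyldimethylsilyl)oxy]methyl}-2-methyloxiran-2-yl]prop-2-enal | O=C/C=C\[C@@]1(C)O[C@@H]1CO[Si](C)(C)C(C)(C)C
F5 | step 12 | methyl (2Z,4Z)-5-[(2R,3R)-3-{[(tert-butyldimethylsilyl)oxy]methyl}-2-methyloxiran-2-yl]-2-iodopenta-2,4-dienoate | COC(=O)/C(I)=C/C=C\[C@@]1(C)O[C@@H]1CO[Si](C)(C)C(C)(C)C
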